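With the ring numbered C1 (quaternary carbinol), C2 (ketone), C3 (CH2), C4–C6 (the three oxygenated CH), the ring is cut into C1–C2–C3 and C4–C5–C6. The key step is a one-pot [3+3] annulation that uses the fact that C4 and C6 are both β to the C2 carbonyl: the silyl dienol ether of methyl vinyl ketone adds to a D-glyceraldehyde-derived α-benzoyloxy aldehyde (C3–C4, Felkin control from C5), then a sulfide-triggered Morita–Baylis–Hillman closure onto the acetal terminus forms C1–C6. The precursor is thus an acyclic aldehyde–acetal; a later allylic transposition and an anti-selective cis-dihydroxylation set C1 and C6.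

Key step: step 5

Remarks on the chemistry:
- Compound 1 is taken as the commercial D-glyceraldehyde acetonide and 7 as the commercial silyl dienol ether.
- The methoxy-bearing carbon of 9 and 10 is drawn as the expected major epimer (trans to the benzoate); both epimers converge in step 6, where this carbon becomes sp2.
- In step 5 the difluoroboron aldolate is assumed to exchange to the triethylsilyl ether with Et3SiOTf; if it does not, the free alcohol would be silylated conventionally before step 6.

Step 1
Reactants: 1 (R)-2,2-dimethyl-1,3-dioxolane-4-carbaldehyde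
Product: 2 (R)-3,3-dimethoxypropane-1,2-diol
Conditions: MeOH, Amberlyst-15 (H+), rt; filter, evaporate, repeat once
Reagents that add atoms: methanol, CO
Why: Acid-catalysed acetalisation of the aldehyde with concurrent transketalisation of the acetonide in excess methanol should give the dimethyl acetal diol, and the stereocentre is not enolised under mild acid, so it stays (R).

Step 2
Reactants: 2 (R)-3,3-dimethoxypropane-1,2-diol
Product: 4 (R)-1-[(tert-butyldimethylsilyl)oxy]-3,3-dimethoxypropan-2-yl benzoate, via primary TBS ether 3 (not isolated)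
Conditions: TBSCl, imidazole, CH2Cl2, −20 → 0 °C; then BzCl, pyridine, DMAP (cat.), 0 °C → rt
Reagents that add atoms: tert-butyldimethylsilyl chloride, CC(C)(C)[Si](C)(C)Cl; benzoyl chloride, O=C(Cl)c1ccccc1
Why: The bulky silyl chloride should silylate the primary hydroxyl selectively, and DMAP-catalysed acylation then benzoylates the remaining secondary hydroxyl without touching the stereocentre.

Step 3
Reactants: 4 (R)-1-[(tert-butyldimethylsilyl)oxy]-3,3-dimethoxypropan-2-yl benzoate
Product: 5 (R)-3-hydroxy-1,1-dimethoxypropan-2-yl benzoate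
Conditions: HF·pyridine, pyridine, THF, 0 °C → rt
Reagents that add atoms: none
Why: Fluoride-driven silyl ether cleavage under buffered, weakly acidic conditions should leave the benzoate and the dimethyl acetal intact and disfavour 2→1 benzoyl migration.

Step 4
Reactants: 5 (R)-3-hydroxy-1,1-dimethoxypropan-2-yl benzoate
Product: 6 (R)-1,1-dimethoxy-3-oxopropan-2-yl benzoate
Conditions: Dess–Martin periodinane, NaHCO3, CH2Cl2, 0 °C → rt; filtered and used crude at once
Reagents that add atoms: none
Why: Dess–Martin oxidation of the primary alcohol under buffered, non-basic conditions should give the α-benzoyloxy aldehyde without epimerisation or β-elimination of methanol.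

Step 5
Reactants: 6 (R)-1,1-dimethoxy-3-oxopropan-2-yl benzoate; 7 2-(trimethylsilyloxy)buta-1,3-diene
Product: 10 (1S,2R,6R)-2-methoxy-3-methylidene-4-oxo-6-[(triethylsilyl)oxy]cyclohexyl benzoate, via silyl aldol vinyl ketone 8 (not isolated), via cyclic sulfonium triflate 9 (not isolated)
Conditions: 7 (1.1 equiv), BF3·OEt2, CH2Cl2, −78 °C; then 2,6-lutidine, Et3SiOTf, Me2S, −78 → −30 °C; then DBU, 0 °C
Reagents that add atoms: triethylsilyl trifluoromethanesulfonate, CC[Si](CC)(CC)OS(=O)(=O)C(F)(F)F
Why: BF3 activates only the aldehyde, so the CH2 terminus of the silyl dienol ether adds to it in a Mukaiyama aldol (open transition state) to form C3–C4 and, after silyl exchange, the β-silyloxy vinyl ketone 8; Me2S then adds to the silyl-triflate-activated enone to give a β-sulfonio silyl enol ether whose C1 attacks the oxocarbenium ion released from the dimethyl acetal (C1–C6), and DBU expels Me2S from 9 to leave the exocyclic enone. The closest known reactions are the Mukaiyama aldol of 2-silyloxybutadienes and the sulfide/silyl triflate-mediated (chalcogeno) Morita–Baylis–Hillman reaction of enones with acetals, here run in tandem and intramolecularly. The ring closes in a 6-(enolendo)-exo-trig mode. The new C4 stereocentre is set by polar Felkin–Anh addition anti to the C5 benzoate (4,5-anti, which is cis on the ring), the bought C5 centre being the only control element; the C6 methoxy centre (expected trans to the benzoate through neighbouring-group participation) and C1 need no control because both become sp2 before the final stereocentres are set. The step needs the aldehyde to react before the acetal, which BF3 at −78 °C should secure because the α-acyloxy acetal ionises only with the silyl triflate, and it needs an unambiguous C1 nucleophile, which is secured because the enol ether arises regiospecifically from sulfide addition and not from deprotonation.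

Step 6
Reactants: 10 (1S,2R,6R)-2-methoxy-3-methylidene-4-oxo-6-[(triethylsilyl)oxy]cyclohexyl benzoate
Product: 11 [(3S,4R)-3-(benzoyloxy)-6-oxo-4-[(triethylsilyl)oxy]cyclohex-1-en-1-yl]methyl benzoate
Conditions: PhCO2H (3 equiv), DABCO (1 equiv), MeCN, 40 °C
Reagents that add atoms: benzoic acid, O=C(O)c1ccccc1
Why: Proposed new method: DABCO adds to the exocyclic enone, the resulting C1 enolate expels the C6 methoxide in an E1cB step (benzoic acid protonates it), and benzoate displaces DABCO at the primary allylic carbon, an overall SN2′ transposition driven by formation of the endocyclic trisubstituted enone; the closest known reaction is the DABCO-catalysed allylic substitution and 1,3-transposition of Morita–Baylis–Hillman acetates and carbonates, which is not established for an ether leaving group; the C6 stereocentre disappears and C4 and C5 are untouched.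

Step 7
Reactants: 11 [(3S,4R)-3-(benzoyloxy)-6-oxo-4-[(triethylsilyl)oxy]cyclohex-1-en-1-yl]methyl benzoate
Product: 12 [(1S,2S,3S,4R)-3-(benzoyloxy)-1,2-dihydroxy-6-oxo-4-[(triethylsilyl)oxy]cyclohexyl]methyl benzoate
Conditions: OsO4 (5 mol %), NMO, citric acid, t-BuOH/H2O, rt
Reagents that add atoms: osmium tetroxide, O=[Os](=O)(=O)=O; N-methylmorpholine N-oxide, C[N+]1([O-])CCOCC1; water, O
Why: Upjohn cis-dihydroxylation of the C1=C6 enone bond should occur on the ring face opposite to the allylic C5 benzoate and the C4 silyl ether (both on the same face), which places the C1 and C6 hydroxyls cis to each other and the C6 hydroxyl trans to the C5 benzoate.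

Step 8
Reactants: 12 [(1S,2S,3S,4R)-3-(benzoyloxy)-1,2-dihydroxy-6-oxo-4-[(triethylsilyl)oxy]cyclohexyl]methyl benzoate
Product: 13 [(1S,2S,3R,4R)-3-(benzoyloxy)-1,2,4-trihydroxy-6-oxocyclohexyl]methyl benzoate
Conditions: HF·pyridine, THF, 0 °C
Reagents that add atoms: none
Why: Weakly acidic fluoride desilylation of the secondary triethylsilyl ether should free the C4 hydroxyl, and the non-basic medium avoids benzoyl migration and β-elimination of the β-hydroxy ketone.

Compound list
1 | (R)-2,2-dimethyl-1,3-dioxolane-4-carbaldehyde (D-glyceraldehyde acetonide) | O=C[C@H]1COC(C)(C)O1 | starting material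
2 | (R)-3,3-dimethoxypropane-1,2-diol | OC[C@@H](O)C(OC)OC | intermediate
3 | (R)-3-[(tert-butyldimethylsilyl)oxy]-1,1-dimethoxypropan-2-ol | CC(C)(C)[Si](C)(C)OC[C@@H](O)C(OC)OC | intermediate (not isolated)
4 | (R)-1-[(tert-butyldimethylsilyl)oxy]-3,3-dimethoxypropan-2-yl benzoate | CC(C)(C)[Si](C)(C)OC[C@@H](OC(=O)c1ccccc1)C(OC)OC | intermediate
5 | (R)-3-hydroxy-1,1-dimethoxypropan-2-yl benzoate | OC[C@@H](OC(=O)c1ccccc1)C(OC)OC | intermediate
6 | (R)-1,1-dimethoxy-3-oxopropan-2-yl benzoate | O=C[C@@H](OC(=O)c1ccccc1)C(OC)OC | intermediate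
7 | 2-(trimethylsilyloxy)buta-1,3-diene | C=CC(=C)O[Si](C)(C)C | starting material
8 | (5R,6R)-7,7-dimethoxy-3-oxo-5-[(triethylsilyl)oxy]hept-1-en-6-yl benzoate | C=CC(=O)C[C@@H](O[Si](CC)(CC)CC)[C@@H](OC(=O)c1ccccc1)C(OC)OC | intermediate (not isolated)
9 | {[3-(benzoyloxy)-2-methoxy-6-oxo-4-[(triethylsilyl)oxy]cyclohexyl]methyl}dimethylsulfonium triflate (3-OBz and 4-OSiEt3 cis, 2-OMe trans to 3-OBz, epimers at C-1) | C[S+](C)CC1C(=O)C[C@@H](O[Si](CC)(CC)CC)[C@@H](OC(=O)c2ccccc2)[C@@H]1OC.[O-]S(=O)(=O)C(F)(F)F | intermediate (not isolated)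
10 | (1S,2R,6R)-2-methoxy-3-methylidene-4-oxo-6-[(triethylsilyl)oxy]cyclohexyl benzoate | C=C1C(=O)C[C@@H](O[Si](CC)(CC)CC)[C@@H](OC(=O)c2ccccc2)[C@@H]1OC | intermediate
11 | [(3S,4R)-3-(benzoyloxy)-6-oxo-4-[(triethylsilyl)oxy]cyclohex-1-en-1-yl]methyl benzoate | O=C(OCC1=C[C@H](OC(=O)c2ccccc2)[C@H](O[Si](CC)(CC)CC)CC1=O)c1ccccc1 | intermediate
12 | [(1S,2S,3S,4R)-3-(benzoyloxy)-1,2-dihydroxy-6-oxo-4-[(triethylsilyl)oxy]cyclohexyl]methyl benzoate (the 4-O-triethylsilyl ether of the target) | O=C(OC[C@@]1(O)C(=O)C[C@@H](O[Si](CC)(CC)CC)[C@@H](OC(=O)c2ccccc2)[C@@H]1O)c1ccccc1 | intermediate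
13 | [(1S,2S,3R,4R)-3-(benzoyloxy)-1,2,4-trihydroxy-6-oxocyclohexyl]methyl benzoate | O=C(OC[C@@]1(O)C(=O)C[C@@H](O)[C@@H](OC(=O)c2ccccc2)[C@@H]1O)c1ccccc1 | target

Total step count: 8. Longest linear sequence: 8 steps (1 → 13); the only other building block, 7, is commercial.

Steps most likely to fail

Step 6 (proposed new method). The allylic methoxide may not be expelled, so that conjugate addition of the amine simply reverses, or the basic medium may trigger β-elimination of the C4 silyloxy group. The fallback uses known chemistry, sets out from 8 and comes back at 11. For it, step 5 is worked up after the silyl exchange, before Me2S is added, and 8 is isolated. Chemoselective unmasking of its dimethyl acetal (Et3SiOTf, 2,4,6-collidine, then water) should give the keto-aldehyde (2R,3R)-1,5-dioxo-3-[(triethylsilyl)oxy]hept-6-en-2-yl benzoate F1. An intramolecular Morita–Baylis–Hillman reaction of the vinyl ketone with this aldehyde (Me2S, TiCl4, CH2Cl2, −78 °C, or PMe3) closes the same C1–C6 bond and gives the α-methylene-β-hydroxy ketone (1S,6R)-2-hydroxy-3-methylidene-4-oxo-6-[(triethylsilyl)oxy]cyclohexyl benzoate F2, whose carbinol epimers are both usable. Benzoylation (BzCl, pyridine, DMAP) gives the secondary allylic benzoate (1S,6R)-3-methylidene-4-oxo-6-[(triethylsilyl)oxy]cyclohexane-1,2-diyl dibenzoate F3. DABCO-catalysed 1,3-transposition of this Baylis–Hillman ester, known for the corresponding acetates, then gives 11.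

Step 5 (key step). The acetal may ionise too early, the vinyl ketone may polymerise or close by oxa-Michael addition, or the Felkin preference in the aldol stage may be poor. The fallback sets out from 6, comes back at 11 and makes the two ring bonds in separate steps. Mukaiyama aldol of 6 with 2-(trimethylsilyloxy)propene (BF3·OEt2, −78 °C, then Et3SiOTf, 2,6-lutidine) should give the methyl ketone (2R,3R)-1,1-dimethoxy-5-oxo-3-[(triethylsilyl)oxy]hexan-2-yl benzoate F4. Acetal unmasking (Et3SiOTf, 2,4,6-collidine, then water) gives the keto-aldehyde (2R,3R)-1,5-dioxo-3-[(triethylsilyl)oxy]hexan-2-yl benzoate F5. Amine-catalysed intramolecular aldol condensation (Bn2NH·TFA, benzene) closes the enone (1S,6R)-4-oxo-6-[(triethylsilyl)oxy]cyclohex-2-en-1-yl benzoate F6. Morita–Baylis–Hillman hydroxymethylation (aqueous formaldehyde, imidazole, THF) gives (1S,6R)-3-(hydroxymethyl)-4-oxo-6-[(triethylsilyl)oxy]cyclohex-2-en-1-yl benzoate F7, and benzoylation (BzCl, pyridine) gives 11.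

Step 4. The α-benzoyloxy β,β-dimethoxy aldehyde may epimerise at the α-carbon or lose methanol by β-elimination during oxidation or handling. The fallback sets out from 5 and comes back at 11. Acetal exchange of 5 with ethylene glycol (PPTS, benzene, reflux, removal of methanol) should give the cyclic acetal (R)-1-(1,3-dioxolan-2-yl)-2-hydroxyethyl benzoate F8. Dess–Martin oxidation gives (R)-1-(1,3-dioxolan-2-yl)-2-oxoethyl benzoate F9, in which β-elimination would require ring opening. Under the conditions of step 5, F9 should give (1S,2R,6R)-3-methylidene-4-oxo-6-[(triethylsilyl)oxy]-2-{2-[(triethylsilyl)oxy]ethoxy}cyclohexyl benzoate F10. The conditions of step 6 then expel the silylated glycol arm in place of methanol and give 11.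

Further compounds
F1 | step 6 | (2R,3R)-1,5-dioxo-3-[(triethylsilyl)oxy]hept-6-en-2-yl benzoate | C=CC(=O)C[C@@H](O[Si](CC)(CC)CC)[C@@H](OC(=O)c1ccccc1)C=O
F2 | step 6 | (1S,6R)-2-hydroxy-3-methylidene-4-oxo-6-[(triethylsilyl)oxy]cyclohexyl benzoate (C-2 epimers) | C=C1C(=O)C[C@@H](O[Si](CC)(CC)CC)[C@@H](OC(=O)c2ccccc2)C1O
F3 | step 6 | (1S,6R)-3-methylidene-4-oxo-6-[(triethylsilyl)oxy]cyclohexane-1,2-diyl dibenzoate (C-2 epimers) | C=C1C(=O)C[C@@H](O[Si](CC)(CC)CC)[C@@H](OC(=O)c2ccccc2)C1OC(=O)c1ccccc1
F4 | step 5 | (2R,3R)-1,1-dimethoxy-5-oxo-3-[(triethylsilyl)oxy]hexan-2-yl benzoate | CC(=O)C[C@@H](O[Si](CC)(CC)CC)[C@@H](OC(=O)c1ccccc1)C(OC)OC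
F5 | step 5 | (2R,3R)-1,5-dioxo-3-[(triethylsilyl)oxy]hexan-2-yl benzoate | CC(=O)C[C@@H](O[Si](CC)(CC)CC)[C@@H](OC(=O)c1ccccc1)C=O
F6 | step 5 | (1S,6R)-4-oxo-6-[(triethylsilyl)oxy]cyclohex-2-en-1-yl benzoate | O=C1C=C[C@H](OC(=O)c2ccccc2)[C@H](O[Si](CC)(CC)CC)C1
F7 | step 5 | (1S,6R)-3-(hydroxymethyl)-4-oxo-6-[(triethylsilyl)oxy]cyclohex-2-en-1-yl benzoate | O=C1C(CO)=C[C@H](OC(=O)c2ccccc2)[C@H](O[Si](CC)(CC)CC)C1
F8 | step 4 | (R)-1-(1,3-dioxolan-2-yl)-2-hydroxyethyl benzoate | OC[C@@H](OC(=O)c1ccccc1)C1OCCO1
F9 | step 4 | (R)-1-(1,3-dioxolan-2-yl)-2-oxoethyl benzoate | O=C[C@@H](OC(=O)c1ccccc1)C1OCCO1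
F10 | step 4 | (1S,2R,6R)-3-methylidene-4-oxo-6-[(triethylsilyl)oxy]-2-{2-[(triethylsilyl)oxy]ethoxy}cyclohexyl benzoate | C=C1C(=O)C[C@@H](O[Si](CC)(CC)CC)[C@@H](OC(=O)c2ccccc2)[C@@H]1OCCO[Si](CC)(CC)CC
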